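The route rests on opening the pyran ring (ring D) of the 2,2-dimethyl-2H-chromene at O1–C8a and C4–C4a. Because O1 lies para to C6, the carbon that later binds C2 of the chromanone, the aryl ether precursor is a para-disubstituted benzene whose two ortho carbons are equivalent. In one flask a tertiary propargylic alkoxide is O-arylated by a diaryliodonium salt and the resulting aryl propargyl ether is heated: Claisen shift, hydrogen shift and oxa-6π closure give 6-bromo-2,2-dimethylchromene from two achiral commercial compounds. Its boronic acid is then added to a 6,8-diprenylchromone under chiral rhodium catalysis, which sets C2 as S.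

Key step: step 4

Remark 1: chromene atoms are numbered O1, C2, C3, C4, C4a, C5 to C8, C8a; chromanone and chromone positions are named as such where used.
Remark 2: compounds 1, 4, 6 and 7 are taken as commercially available.
Remark 3: the bisphosphine in step 6 is (S)-6,6'-dimethoxy-2,2'-bis[bis(3,4,5-trifluorophenyl)phosphino]-1,1'-biphenyl, abbreviated (S)-TFP-MeO-BIPHEP. Its sense of induction is assigned by analogy with aryl transfer from rhodium complexes of (S)-biaryl bisphosphines to cyclic enones; should the addition deliver the 2R series, the (R)-ligand is used and nothing else changes.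

Step 1
Reactants: 1 7-hydroxy-4H-chromen-4-one
Product: 2 7-hydroxy-6,8-diiodo-4H-chromen-4-one
Conditions: NIS (2.2 equiv), TsOH·H2O (10 mol %), MeCN, rt
Reagents that add atoms: N-iodosuccinimide, O=C1CCC(=O)N1I
Why: Electrophilic aromatic iodination of a phenol, in which the 7-hydroxyl activates its two ortho carbons C6 and C8 (the para carbon C4a is quaternary) far more than the electron-poor pyranone C3, so two equivalents of the iodonium source should stop at the 6,8-diiodide.

Step 2
Reactants: 2 7-hydroxy-6,8-diiodo-4H-chromen-4-one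
Product: 3 7-[(tert-butyldimethylsilyl)oxy]-6,8-diiodo-4H-chromen-4-one
Conditions: TBSCl, imidazole, DMF, rt
Reagents that add atoms: tert-butyldimethylsilyl chloride, CC(C)(C)[Si](C)(C)Cl
Why: Imidazole-promoted O-silylation of the acidic, iodine-flanked phenol, giving a silyl ether that should tolerate the palladium and rhodium steps and leave later under buffered fluoride without acid or strong base.

Step 3
Reactants: 3 7-[(tert-butyldimethylsilyl)oxy]-6,8-diiodo-4H-chromen-4-one; 4 tributyl(3-methylbut-2-en-1-yl)stannane
Product: 5 7-[(tert-butyldimethylsilyl)oxy]-6,8-bis(3-methylbut-2-en-1-yl)-4H-chromen-4-one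
Conditions: 4 (3 equiv), Pd(PPh3)4 (10 mol %), CuI (20 mol %), 1,4-dioxane, 100 °C
Reagents that add atoms: none
Why: Double Stille coupling in which zerovalent palladium inserts into each aryl C–I bond, the allylic stannane transmetalates (helped by CuI) and reductive elimination at the tin-bearing carbon should give the linear prenyl groups at C6 and C8, while chromone, silyl ether and trisubstituted alkenes are inert.

Step 4
Reactants: 6 2-methylbut-3-yn-2-ol; 7 bis(4-bromophenyl)iodonium trifluoromethanesulfonate
Product: 12 6-bromo-2,2-dimethyl-2H-chromene, via sodium 2-methylbut-3-yn-2-olate 8 (not isolated), via aryl propargyl ether 9 (not isolated), via ortho-allenylphenol 10 (not isolated), via ortho-quinone methide 11 (not isolated)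
Conditions: 6 (1.1 equiv), NaH (1.05 equiv), toluene, 0 °C to rt; 7 (1.0 equiv), rt; then PhNEt2, 190 °C (toluene distilled off)
Reagents that add atoms: none
Why: Alkoxide 8 adds to the trivalent iodine of 7 and ligand coupling with loss of 1-bromo-4-iodobenzene forms the aryl C–O bond of ether 9 at the ipso carbon, so bromine stays para to oxygen; at 190 °C ether 9 undergoes the aromatic propargyl Claisen [3,3] shift, which forms the C4–C4a bond, and the dienone enolises to ortho-allenylphenol 10. A 1,5-hydrogen shift from O–H to the central allene carbon gives ortho-quinone methide 11, and ring D closes as a six-membered ring by a thermally allowed disrotatory oxa-6π electrocyclisation that remakes the O1–C2 bond broken in the Claisen step, so the net new bonds are aryl–O1 and aryl–C4. The closest known reactions are the metal-free O-arylation of tertiary alkoxides with diaryliodonium salts and the thermal conversion of aryl 1,1-dimethylpropargyl ethers into 2,2-dimethyl-2H-chromenes, here run in one flask. No stereocentre is created. The step needs regioselectivity in the C–C bond formation and O- over C-arylation of the alkynol: the two carbons ortho to oxygen in 9 are equivalent by symmetry, so only the 6-bromo isomer can arise, and NaH removes only the hydroxyl proton, so no acetylide is present. The gem-dimethyl group speeds the sigmatropic step and the basic amine solvent suppresses acid-catalysed closure to a benzofuran.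

Step 5
Reactants: 12 6-bromo-2,2-dimethyl-2H-chromene
Product: 15 (2,2-dimethyl-2H-chromen-6-yl)boronic acid, via chromenyllithium 13 (not isolated), via lithium aryltriisopropoxyborate 14 (not isolated)
Conditions: n-BuLi, THF, −78 °C; B(OiPr)3, −78 °C to rt; 1 M HCl, 0 °C
Reagents that add atoms: triisopropyl borate, CC(C)OB(OC(C)C)OC(C)C; water, O
Why: Lithiation–borylation, in which bromine–lithium exchange at −78 °C should outrun any addition to the C3=C4 bond and trapping of aryllithium 13 by the borate, then brief cold hydrolysis of ate complex 14, gives the boronic acid.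

Step 6
Reactants: 5 7-[(tert-butyldimethylsilyl)oxy]-6,8-bis(3-methylbut-2-en-1-yl)-4H-chromen-4-one; 15 (2,2-dimethyl-2H-chromen-6-yl)boronic acid
Product: 16 (2S)-7-[(tert-butyldimethylsilyl)oxy]-2-(2,2-dimethyl-2H-chromen-6-yl)-6,8-bis(3-methylbut-2-en-1-yl)chroman-4-one
Conditions: 15 (2 equiv), [Rh(OH)((S)-TFP-MeO-BIPHEP)]2 (3 mol % Rh), toluene/H2O (10:1), 30 °C
Reagents that add atoms: none
Why: Hayashi–Miyaura asymmetric 1,4-addition, in which the aryl group is transmetalated to monovalent rhodium, the chromone C2=C3 bond inserts with aryl delivery to the Re face of C2 (O1 > C3 > H) under control of the C2-symmetric (S)-bisphosphine, and water protonates the rhodium enolate, so that C2 of the chromanone is set as S by the catalyst.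

Step 7
Reactants: 16 (2S)-7-[(tert-butyldimethylsilyl)oxy]-2-(2,2-dimethyl-2H-chromen-6-yl)-6,8-bis(3-methylbut-2-en-1-yl)chroman-4-one
Product: 17 (2S)-2-(2,2-dimethyl-2H-chromen-6-yl)-7-hydroxy-6,8-bis(3-methylbut-2-en-1-yl)chroman-4-one
Conditions: Bu4NF, AcOH (1:1), THF, 0 °C
Reagents that add atoms: none
Why: Fluoride-mediated cleavage of the aryl silyl ether driven by the strong Si–F bond, with acetic acid buffering phenoxide and fluoride basicity so that the chromanone ring should not open by retro-oxa-Michael reaction and C2 keeps its S configuration.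

Compound list
1 | 7-hydroxy-4H-chromen-4-one | O=c1ccoc2cc(O)ccc12 | starting material
2 | 7-hydroxy-6,8-diiodo-4H-chromen-4-one | O=c1ccoc2c(I)c(O)c(I)cc12 | intermediate
3 | 7-[(tert-butyldimethylsilyl)oxy]-6,8-diiodo-4H-chromen-4-one | O=c1ccoc2c(I)c(O[Si](C)(C)C(C)(C)C)c(I)cc12 | intermediate
4 | tributyl(3-methylbut-2-en-1-yl)stannane | CCCC[Sn](CCCC)(CCCC)CC=C(C)C | starting material
5 | 7-[(tert-butyldimethylsilyl)oxy]-6,8-bis(3-methylbut-2-en-1-yl)-4H-chromen-4-one | CC(C)=CCc1cc2c(=O)ccoc2c(CC=C(C)C)c1O[Si](C)(C)C(C)(C)C | intermediate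
6 | 2-methylbut-3-yn-2-ol | CC(C)(O)C#C | starting material
7 | bis(4-bromophenyl)iodonium trifluoromethanesulfonate | Brc1ccc(cc1)[I+]c1ccc(Br)cc1.[O-]S(=O)(=O)C(F)(F)F | starting material
8 | sodium 2-methylbut-3-yn-2-olate | [Na+].CC(C)([O-])C#C | intermediate
9 | 1-bromo-4-[(2-methylbut-3-yn-2-yl)oxy]benzene | CC(C)(C#C)Oc1ccc(Br)cc1 | intermediate
10 | 4-bromo-2-(3-methylbuta-1,2-dien-1-yl)phenol | CC(C)=C=Cc1cc(Br)ccc1O | intermediate
11 | (6Z)-4-bromo-6-(3-methylbut-2-en-1-ylidene)cyclohexa-2,4-dien-1-one | CC(C)=C/C=C1/C=C(Br)C=CC1=O | intermediate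
12 | 6-bromo-2,2-dimethyl-2H-chromene | CC1(C)C=Cc2cc(Br)ccc2O1 | intermediate
13 | (2,2-dimethyl-2H-chromen-6-yl)lithium | [Li]c1ccc2OC(C)(C)C=Cc2c1 | intermediate
14 | lithium (2,2-dimethyl-2H-chromen-6-yl)tri(propan-2-yloxy)borate | [Li+].CC(C)O[B-](OC(C)C)(OC(C)C)c1ccc2OC(C)(C)C=Cc2c1 | intermediate
15 | (2,2-dimethyl-2H-chromen-6-yl)boronic acid | OB(O)c1ccc2OC(C)(C)C=Cc2c1 | intermediate
16 | (2S)-7-[(tert-butyldimethylsilyl)oxy]-2-(2,2-dimethyl-2H-chromen-6-yl)-6,8-bis(3-methylbut-2-en-1-yl)chroman-4-one | CC(C)=CCc1cc2c(c(CC=C(C)C)c1O[Si](C)(C)C(C)(C)C)O[C@H](c1ccc3c(c1)C=CC(C)(C)O3)CC2=O | intermediate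
17 | (2S)-2-(2,2-dimethyl-2H-chromen-6-yl)-7-hydroxy-6,8-bis(3-methylbut-2-en-1-yl)chroman-4-one | CC(C)=CCc1cc2c(c(CC=C(C)C)c1O)O[C@H](c1ccc3c(c1)C=CC(C)(C)O3)CC2=O | target

Total step count: 7.
Longest linear sequence: 5 steps (steps 1, 2, 3, 6 and 7, from compound 1).

Steps most likely to fail

Step 4. Ortho-deprotonation of the iodonium salt by the hindered tertiary alkoxide (an aryne-type pathway that would scramble the position of bromine), or decomposition of the salt, may outrun ligand coupling, so that O-arylation is inefficient. The fallback sets out from compound 6 and comes back at compound 12. The same alkoxide 8 is arylated by nucleophilic aromatic substitution on 1-fluoro-4-nitrobenzene (NaH, DMF, 0 °C to rt) to give 1-[(2-methylbut-3-yn-2-yl)oxy]-4-nitrobenzene F1. This is heated in the same flask after dilution with 1,2-dichlorobenzene (180 °C), so that the same Claisen, hydrogen-shift and oxa-6π sequence should give 2,2-dimethyl-6-nitro-2H-chromene F2, again with both aryl bonds made in one operation and the regiochemistry fixed by symmetry. Reduction with Fe and NH4Cl in aqueous ethanol should give 2,2-dimethyl-2H-chromen-6-amine F3, and Sandmeyer-type bromination (t-BuONO, CuBr2, MeCN) returns to 12 at the cost of two extra steps.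

Step 6. Insertion of the electron-rich, 8-substituted chromone into the aryl–rhodium bond may be slow, so that protodeboronation of 15 wins, or enantioface discrimination may be insufficient. The fallback sets out from compounds 5 and 15 and comes back at compound 16. The addition is run without chiral ligand with the more active diene complex [Rh(OH)(cod)]2 (dioxane/H2O, 40 °C) to give racemic 7-[(tert-butyldimethylsilyl)oxy]-2-(2,2-dimethyl-2H-chromen-6-yl)-6,8-bis(3-methylbut-2-en-1-yl)chroman-4-one F4. The stereocentre is then secured by kinetic resolution through asymmetric transfer hydrogenation (RuCl(p-cymene)[(R,R)-TsDPEN], HCO2H/Et3N, EtOAc, rt). The catalyst enantiomer whose hydride delivery creates a 4R carbinol should reduce the 2R ketone to the cis alcohol (2R,4R)-7-[(tert-butyldimethylsilyl)oxy]-2-(2,2-dimethyl-2H-chromen-6-yl)-6,8-bis(3-methylbut-2-en-1-yl)chroman-4-ol F5 and leave (2S)-ketone 16, which is separated by chromatography; at most half of the material can be recovered this way.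

Step 3. The prenyl group may transfer through its γ-carbon (allyl transposition to 1,1-dimethylallyl groups), and the second coupling at the doubly flanked C8–I bond may stall with proto-deiodination. The fallback sets out from compound 3 and comes back at compound 5. The smaller, regiochemically unambiguous allyl group is coupled twice (allyltributylstannane, Pd(PPh3)4, dioxane, 100 °C) to give 7-[(tert-butyldimethylsilyl)oxy]-6,8-di(prop-2-en-1-yl)-4H-chromen-4-one F6. Double cross-metathesis with 2-methylbut-2-ene (second-generation Grubbs catalyst, CH2Cl2, 40 °C) then converts both allyl groups into prenyl groups and returns 5.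

Further compounds
F1 | step 4 | 1-[(2-methylbut-3-yn-2-yl)oxy]-4-nitrobenzene | CC(C)(C#C)Oc1ccc(cc1)[N+](=O)[O-]
F2 | step 4 | 2,2-dimethyl-6-nitro-2H-chromene | CC1(C)C=Cc2cc(ccc2O1)[N+](=O)[O-]
F3 | step 4 | 2,2-dimethyl-2H-chromen-6-amine | CC1(C)C=Cc2cc(N)ccc2O1
F4 | step 6 | racemic 7-[(tert-butyldimethylsilyl)oxy]-2-(2,2-dimethyl-2H-chromen-6-yl)-6,8-bis(3-methylbut-2-en-1-yl)chroman-4-one | CC(C)=CCc1cc2c(c(CC=C(C)C)c1O[Si](C)(C)C(C)(C)C)OC(c1ccc3c(c1)C=CC(C)(C)O3)CC2=O
F5 | step 6 | (2R,4R)-7-[(tert-butyldimethylsilyl)oxy]-2-(2,2-dimethyl-2H-chromen-6-yl)-6,8-bis(3-methylbut-2-en-1-yl)chroman-4-ol | CC(C)=CCc1cc2c(c(CC=C(C)C)c1O[Si](C)(C)C(C)(C)C)O[C@@H](c1ccc3c(c1)C=CC(C)(C)O3)C[C@H]2O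
F6 | step 3 | 7-[(tert-butyldimethylsilyl)oxy]-6,8-di(prop-2-en-1-yl)-4H-chromen-4-one | C=CCc1cc2c(=O)ccoc2c(CC=C)c1O[Si](C)(C)C(C)(C)C
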